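In a one-step world a catalyst clears its charge in a time set by that step, so we begin by asking how long this catalyst needs to pass the starting material through once.

in all of them: protic impurity 0.0500 M; free catalyst 0.2 mol%
- green: starting material 0.050 M; coupling partner 1.10 equiv (fed, over 6.00 s); time 12 s; a stirred flask in which coupling partner is dosed at a steady rate over 6.00 s without added volume, worked up at 12 s
- ochre: starting material 0.050 M (fed, over 6.00 s); coupling partner 1.10 equiv; time 12 s; a stirred flask in which starting material is dosed at a steady rate over 6.00 s without added volume, worked up at 12 s
- amber: starting material 0.050 M; coupling partner 1.10 equiv; a single well-mixed tank run continuously and read at steady state, 12 s in it on average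
- teal: starting material 0.050 M; coupling partner 1.10 equiv; time 12 s; everything together in a closed stirred flask, run for 12 s

    starting material + free catalyst ⇌ catalyst intermediate A (K1 = 49 M⁻¹, k1 = 2400 M⁻¹ s⁻¹)
    coupling partner + catalyst intermediate A ⇌ catalyst intermediate B (K2 = 600 M⁻¹, k2 = 1.4 × 10⁵ M⁻¹ s⁻¹)
    catalyst intermediate B → by-product + catalyst intermediate C (k3 = 670 s⁻¹)
    catalyst intermediate C ⇌ free catalyst + target (K4 = 0.034 M, k4 = 130 s⁻¹)
    coupling partner + protic impurity → quenched reagent (k5 = 4.1 M⁻¹ s⁻¹)
    starting material + target → side product A (k6 = 0.65 M⁻¹ s⁻¹)
    starting material + by-product → side product B (k7 = 0.79 M⁻¹ s⁻¹)

- the set-up with the highest amount of target at the outlet or at the end, in percent of the starting material put in ("none" if the first two lie within 2 percentage points) (green / ochre / amber / teal / none)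
- amount of target at the outlet or at the end, in percent of the starting material put in, green
- amount of target at the outlet or at the end, in percent of the starting material put in, ochre
- amount of target at the outlet or at the end, in percent of the starting material put in, amber
- amount of target at the outlet or at the end, in percent of the starting material put in, teal

- percentages count the starting material that a species holds: one side product A counts as two
- the stated concentrations are those of everything mixed, before any reaction; amounts are the same in each set-up
- the feed brings no volume worth counting
- run time (green): 12 s

We can reckon that time in two ways. Taking the entry, where starting material at its charged concentration binds free catalyst, as the sole step gives 4.17 s. Taking the exit, where catalyst intermediate C releases target, as the sole step gives 3.85 s. The two nearly agree, but each cheats: each places the whole catalyst at its own step, and a catalyst molecule stands at one step at a time.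

The symmetric case sets the zero of the scale. With two nearly equal steps, a catalyst molecule waits about half of its cycle at each, so the two steps together take about twice the exit figure. The waits therefore add. With the step from catalyst intermediate B included, the cycle time is 17.5 ms, and its inverse is the usual turnover frequency. The coupling step adds 0.130 ms at the charged level of coupling partner, much less than the cycle time, so we leave it out.

Dividing the cycle time by the catalyst loading gives the clearing time, the time to pass the whole charge through at the speed of a fresh flask: 8.76 s.

Our reckoning goes one step further. In teal the half-life of coupling partner against the impurity, with the other concentrations as charged, is 3.4 s, shorter than the clearing time, so the quench starts out ahead of the catalyst. In green one equivalent arrives in 5.45 s, also sooner than the clearing time, so even the dose outruns a fresh catalyst. We stop there and commit to no yields; the clearing time leaves out target returning to the catalyst.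

The forecast does give yields. It names green as best, with 61% for green, 49% for ochre, 43% for amber and 54% for teal, on the ground that “dosing it keeps its level low and saves it for the coupling”.

The simulation ranks green first, with 59.0% of target in green, 47.2% in ochre, 43.2% in amber and 53.7% in teal. Green's run of 12 s is longer than the clearing time, yet at its end green still holds 21.2% of its starting material, and 0.0199 M of quenched reagent against 0.0249 M in teal. For the flask like green but charged with 0.013 M of starting material, the same sum gives a clearing time of 20.6 s, longer than its run, so a fresh-flask speed would pass 58.3% of its charge. That flask ended at 12.0 s with 36.0% as target and 59.4% as unused starting material.

All constants stand for no real mixture.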